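The readings are simulated from invented constants, and the scatter is random.

Answer 4 questions about these flasks, two orders, one share and one choice from a list, by dividing one rate by another.

all flasks: free catalyst 0.00300 M

| run | substrate | coupling partner | target | time |
|---|---|---|---|---|
| south-west | 0.600 M | 0.900 M |  |  |
| south | 0.360 M | 0.660 M |  |  |
| east | 0.600 M | 0.900 M | 0.180 M |  |
| north-west | 0.600 M | 1.80 M |  |  |
| north-east | 0.300 M | 2.70 M |  | 7.6 h |

| run | time / h | [target] / M |
|---|---|---|
| south-west run | 0.30 | 0.014 |
| south-west run | 0.48 | 0.032 |
| south-west run | 0.76 | 0.047 |
| south-west run | 1.2 | 0.069 |
| south-west run | 1.9 | 0.101 |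
| south-west run | 3.0 | 0.137 |
| south-west run | 4.8 | 0.164 |
| south-west run | 7.6 | 0.191 |
| south run | 0.30 | 0.008 |
| south run | 0.48 | 0.015 |
| south run | 0.76 | 0.024 |
| south run | 1.2 | 0.031 |
| south run | 1.9 | 0.050 |
| south run | 3.0 | 0.063 |
| south run | 4.8 | 0.091 |
| south run | 7.6 | 0.111 |
| east run | 0.30 | 0.196 |
| east run | 0.48 | 0.199 |
| east run | 0.76 | 0.210 |
| east run | 1.2 | 0.218 |
| east run | 1.9 | 0.238 |
| east run | 3.0 | 0.256 |
| east run | 4.8 | 0.269 |
| east run | 7.6 | 0.270 |
| north-west run | 0.30 | 0.042 |
| north-west run | 0.48 | 0.057 |
| north-west run | 0.76 | 0.092 |
| north-west run | 1.2 | 0.124 |
| north-west run | 1.9 | 0.162 |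
| north-west run | 3.0 | 0.187 |
| north-west run | 4.8 | 0.196 |
| north-west run | 7.6 | 0.179 |

(scatter of a reading: 0.003 M)

- Overall: substrate + coupling partner -> target, with free catalyst as catalyst.
- Constant volume, constant temperature.
- "The second partner" is coupling partner.
- An order is taken over about fifteen percent of the charge, up and down.

- reaction order in [coupling partner] at the outset, round the charge of the south-west run, defined at two percent of the substrate turned into target
- reaction order in [substrate] at the outset, round the charge of the south-west run, defined at two percent of the substrate turned into target (one fixed amount of target, the same in the runs compared)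
- target in the north-east run at 7.6 h, as a share of the substrate charged
- which of these the readings show (the substrate kills the catalyst / the product reacts on with the second partner / the second partner is lost in pairs / nothing beyond the main steps / the substrate is lost by itself / an uncatalysed path runs beside)

In the north-west run target falls from 0.196 M at 4.8 h to 0.179 M at 7.6 h, so target is being consumed. With twice the coupling partner of the south-west run, the north-west run holds twice the target at 0.76 h. At 1.2 h the south run holds 0.449 of the target of the south-west run, and the product of its two charges is 0.440 of that run's. I therefore take formation as k·S·R and loss as l·P·R, with S substrate, R partner, P target, and k and l constants, so both my orders are 1. Dividing the two rates removes time and R and leaves σ = l/k: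

dP/dS = −1 + σ·P/S

y = (x − x^σ)/(σ − 1)

Here y is P over the substrate charged and x is S over that charge. Near σ = 1, the peak obeys −ln y ≈ 1 + (σ − 1)/2. Taking the highest reading of the north-west run as its peak gives 1.24, the selectivity factor σ, the loss constant divided by the formation constant. The north-west reading at 0.76 h gives k = 0.135 /M/h.

For the north-east flask, x = exp(−θ), with θ = k·R·t and R taken as its mean. Now test each input. The free catalyst stands at 0.00300 M in the north-west flask and 0.00300 M in the north-east flask, so k carries over. The north-east flask can use 0.600 M of partner, so I take the mean as the partner charge minus the substrate charge.

- One scatter on the early reading moves the share by 0.88 percentage points.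
- One scatter on the highest reading moves it by 0.53 points.
- Using the full partner charge moves it by 3.2 points.

So keep the partner use in the sum. My reckoning gives θ = 2.46 and a share of 15.9%.

The forecast gives 1 for the partner order, 0.8 for the substrate order, 15% for the share and the choice that the product reacts on with the second partner, with the words “formation and loss are both pseudo-first-order at about 0.4 h⁻¹”. Its substrate order differs from my 1.

    2 free catalyst ⇌ catalyst dimer, settled at all times (15400 /M)
    catalyst dimer + substrate + coupling partner → target + catalyst dimer (99.72 /M²/h)
    target + coupling partner → side product (0.1692 /M/h)

The north-east flask gives 15.7% at 7.6 h, the orders are 1.0 in partner and 1.0 in substrate, and the readings show that the product reacts on with the second partner. The south run's early rate of formation is 0.029 M/h, where the forecast read 0.032. Carried to the north-east charge, σ at 1.24 goes with the highest north-west reading, a share of 32.7%, which is 0.0980 M of target, and the 15.7% at 7.6 h is about half of that share.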